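**Plan**
- Retrosynthesis: the two ester C–O bonds are cut first, the enal is taken back to an allylic alcohol and on to an α-methylene γ-lactone, the C=CH2 bond is cut to a phosphonate, the C2–C(α) bond is cut by C–H insertion of an ester-tethered carbene, and the C5–acetyl bond is cut by Stille coupling to 5-bromobenzofuran-3(2H)-one.
- Forward: the benzofuran ring pair is bought. The C5 side chain is finished first (acetyl, carbinol, silyl ether), so that palladium never meets the later allylic aryl ether and the aryl oxygen stays a poor leaving group. The γ-lactone is the only ring made; it is opened again by reduction, then the three oxygens are differentiated and the primary alcohol is oxidised last.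
- Enabling feature: the hydrogen on C2 lies next to the ring oxygen O1, and the oxygen on C3 is two bonds from the carbon that C2 must gain. An acyl tether on that oxygen therefore closes a five-membered lactone onto C2, and fusion to the five-membered O1–C2–C3–C3a–C7a ring allows only the cis arrangement.
- Stereochemistry: C3 (R) and the side-chain carbinol (S) come from two transfer hydrogenations with the same (S,S)-TsDPEN ruthenium catalyst; C2 (R) is copied from C3 through the cis-fused lactone.

Key step: step 7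

Remark: benzofuran numbering is used throughout, and the usual sense of induction of the (S,S)-TsDPEN ruthenium catalyst for aryl ketones is assumed to hold for the benzofuranone (if it does not, the (R,R)-catalyst is used in step 1 only).

**Step 1**
Reactants: 1 5-bromo-1-benzofuran-3(2H)-one
Product: 2 (3R)-5-bromo-2,3-dihydro-1-benzofuran-3-ol
Conditions: RuCl(p-cymene)[(S,S)-TsDPEN] (1 mol%), HCO2H/Et3N (5:2), CH2Cl2, rt
Reagents that add atoms: none
Why: Noyori–Ikariya asymmetric transfer hydrogenation of a cyclic aryl ketone, in which the catalyst should deliver hydride in the sense that gives (S)-1-indanol, here named 3R because the OCH2 carbon outranks the aryl carbon.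

**Step 2**
Reactants: 2 (3R)-5-bromo-2,3-dihydro-1-benzofuran-3-ol; 3 tributyl(1-ethoxyethenyl)stannane
Product: 5 1-[(3R)-3-hydroxy-2,3-dihydro-1-benzofuran-5-yl]ethan-1-one, via enol ether 4 (not isolated)
Conditions: PdCl2(PPh3)2 (5 mol%), toluene, 100 °C; then 0.5 M aq. HCl, THF, 0 °C
Reagents that add atoms: 3 tributyl(1-ethoxyethenyl)stannane, C=C(OCC)[Sn](CCCC)(CCCC)CCCC; water, O
Why: Stille coupling of the aryl bromide with an acetyl-anion equivalent and brief acid hydrolysis of the aryl enol ether should give the methyl ketone, and it is placed here because no ester or allylic aryl ether is yet present for zerovalent palladium to ionise.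

**Step 3**
Reactants: 5 1-[(3R)-3-hydroxy-2,3-dihydro-1-benzofuran-5-yl]ethan-1-one; 6 (diethoxyphosphoryl)acetic acid
Product: 7 (3R)-5-acetyl-2,3-dihydro-1-benzofuran-3-yl (diethoxyphosphoryl)acetate
Conditions: DCC, DMAP (10 mol%), CH2Cl2, 0 °C to rt
Reagents that add atoms: 6 (diethoxyphosphoryl)acetic acid, CCOP(=O)(CC(=O)O)OCC
Why: Steglich esterification acylates at oxygen, so the C3–O bond and its configuration are untouched, and it masks this hydroxyl before the second carbinol is made.

**Step 4**
Reactants: 7 (3R)-5-acetyl-2,3-dihydro-1-benzofuran-3-yl (diethoxyphosphoryl)acetate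
Product: 8 (3R)-5-[(1S)-1-hydroxyethyl]-2,3-dihydro-1-benzofuran-3-yl (diethoxyphosphoryl)acetate
Conditions: RuCl(p-cymene)[(S,S)-TsDPEN] (2 mol%), HCO2H/Et3N (5:2), EtOAc, 30 °C
Reagents that add atoms: none
Why: Noyori–Ikariya asymmetric transfer hydrogenation of an aryl methyl ketone, which with the (S,S)-catalyst should give the (S)-1-arylethanol under catalyst control while ester and phosphonate are inert.

**Step 5**
Reactants: 8 (3R)-5-[(1S)-1-hydroxyethyl]-2,3-dihydro-1-benzofuran-3-yl (diethoxyphosphoryl)acetate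
Product: 9 (3R)-5-[(1S)-1-(triethylsilyloxy)ethyl]-2,3-dihydro-1-benzofuran-3-yl (diethoxyphosphoryl)acetate
Conditions: Et3SiCl, imidazole, CH2Cl2, 0 °C
Reagents that add atoms: chlorotriethylsilane, CC[Si](Cl)(CC)CC
Why: Imidazole-promoted silylation removes the O–H that would trap the carbenoid and installs a silyl ether that can later be cleaved beside a tert-butyldiphenylsilyl ether.

**Step 6**
Reactants: 9 (3R)-5-[(1S)-1-(triethylsilyloxy)ethyl]-2,3-dihydro-1-benzofuran-3-yl (diethoxyphosphoryl)acetate
Product: 10 (3R)-5-[(1S)-1-(triethylsilyloxy)ethyl]-2,3-dihydro-1-benzofuran-3-yl diazo(diethoxyphosphoryl)acetate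
Conditions: 4-acetamidobenzenesulfonyl azide, DBU, MeCN, 0 °C to rt
Reagents that add atoms: 4-acetamidobenzenesulfonyl azide, CC(=O)Nc1ccc(cc1)S(=O)(=O)N=[N+]=[N-]
Why: Regitz diazo transfer to the doubly activated methylene of a phosphonoacetate is a standard reaction and leaves the benzylic ester and the silyl ether alone.

**Step 7**
Reactants: 10 (3R)-5-[(1S)-1-(triethylsilyloxy)ethyl]-2,3-dihydro-1-benzofuran-3-yl diazo(diethoxyphosphoryl)acetate
Product: 11 diethyl [(3R,3aS,8bR)-2-oxo-7-[(1S)-1-(triethylsilyloxy)ethyl]-2,3,3a,8b-tetrahydrofuro[3,2-b][1]benzofuran-3-yl]phosphonate (cis-fused γ-lactone with its oxygen on C3 and its α-carbon on C2; 2S,3R in benzofuran numbering; phosphonate on the convex face)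
Conditions: Rh2(OAc)4 (2 mol%), ClCH2CH2Cl, 80 °C, slow addition of 10, 4 Å molecular sieves
Reagents that add atoms: none
Why: Rh2(OAc)4 (dirhodium tetraacetate, divalent rhodium) takes N2 from 10 to give an electrophilic rhodium carbenoid that inserts into the C2–H bond through a concerted three-centre, hydride-transfer-like transition state, forming the C2–C(α) bond with retention at C2. The closest known reaction type is the dirhodium-catalysed intramolecular C–H insertion of diazo(phosphono)acetates into C–H bonds next to ether oxygen, which gives α-phosphono γ-lactones. The one ring formed, the γ-lactone (O–C(=O)–C(α)–C2–C3), closes by 1,5-insertion, the normal five-membered mode, and is fused across C2–C3 to the dihydrofuran ring. The new centre at C2 is controlled by C3: only the C2 hydrogen cis to the ester oxygen is within reach and a five-five fusion cannot be trans, so 3R fixes C2 in the sense the target needs (named 2S here because phosphorus raises the rank of C(α), 2R after step 8), while the C(α) centre, expected exo, is erased in step 8. The step needs insertion at C2–H in preference to attack on the arene at C4, insertion into the benzylic C3–H bond (β-lactone) and carbene dimerisation; the lone pair of O1 activates C2–H, C3–H is deactivated by its acyloxy group, C4 is shielded by the neighbouring silyloxyethyl group, and slow addition at high dilution keeps the carbenoid concentration low.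

**Step 8**
Reactants: 11 the cis-fused α-phosphono γ-lactone; 12 formaldehyde
Product: 13 (3aR,8bR)-3-methylidene-7-[(1S)-1-(triethylsilyloxy)ethyl]-3a,8b-dihydrofuro[3,2-b][1]benzofuran-2(3H)-one (cis-fused α-methylene γ-lactone; 2R,3R in benzofuran numbering)
Conditions: 37% aq. HCHO, K2CO3, THF, 0 °C
Reagents that add atoms: 12 formaldehyde, C=O
Why: Horner–Wadsworth–Emmons olefination with formaldehyde removes the phosphonate and the C(α) centre, the weakly basic stabilised carbanion should leave the C2–O1 bond intact, and any reversible loss of the electron-rich aryloxide could only re-close to the cis-fused ring.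

**Step 9**
Reactants: 13 the cis-fused α-methylene γ-lactone
Product: 15 (2R,3R)-2-(3-hydroxyprop-1-en-2-yl)-5-[(1S)-1-(triethylsilyloxy)ethyl]-2,3-dihydro-1-benzofuran-3-ol, via methylene lactol 14 (not isolated)
Conditions: i-Bu2AlH (DIBAL-H, 4 equiv), CH2Cl2, −78 to −20 °C; aq. KNaC4H4O6 (potassium sodium tartrate) work-up
Reagents that add atoms: none
Why: Hydride reduction of a lactone with DIBAL-H proceeds by 1,2-addition through the lactol to the allylic alcohol and frees the C3 hydroxyl without breaking any bond at C2 or C3.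

**Step 10**
Reactants: 15 (2R,3R)-2-(3-hydroxyprop-1-en-2-yl)-5-[(1S)-1-(triethylsilyloxy)ethyl]-2,3-dihydro-1-benzofuran-3-ol
Product: 16 (2R,3R)-2-[3-(tert-butyldiphenylsilyloxy)prop-1-en-2-yl]-5-[(1S)-1-(triethylsilyloxy)ethyl]-2,3-dihydro-1-benzofuran-3-ol
Conditions: t-BuPh2SiCl, imidazole, CH2Cl2, 0 °C
Reagents that add atoms: tert-butyl(chloro)diphenylsilane, CC(C)(C)[Si](Cl)(c1ccccc1)c1ccccc1
Why: Silylation with a bulky chlorosilane is selective for the primary allylic alcohol over the hindered secondary benzylic hydroxyl on steric grounds.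

**Step 11**
Reactants: 16 the primary silyl ether with free C3 hydroxyl; 17 3-methylbutanoyl chloride
Product: 18 (2R,3R)-2-[3-(tert-butyldiphenylsilyloxy)prop-1-en-2-yl]-5-[(1S)-1-(triethylsilyloxy)ethyl]-2,3-dihydro-1-benzofuran-3-yl 3-methylbutanoate
Conditions: pyridine, DMAP (10 mol%), CH2Cl2, 0 °C to rt
Reagents that add atoms: 17 3-methylbutanoyl chloride, CC(C)CC(=O)Cl
Why: DMAP-catalysed acylation takes place at oxygen, so the 3R centre is retained, and both silyl ethers tolerate acid chloride and pyridine.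

**Step 12**
Reactants: 18 the C3 isovalerate carrying both silyl ethers
Product: 19 (2R,3R)-2-[3-(tert-butyldiphenylsilyloxy)prop-1-en-2-yl]-5-[(1S)-1-hydroxyethyl]-2,3-dihydro-1-benzofuran-3-yl 3-methylbutanoate
Conditions: HF·pyridine, pyridine, THF, 0 °C
Reagents that add atoms: none
Why: Fluoride-mediated desilylation with pyridine-buffered HF cleaves a triethylsilyl ether much faster than a tert-butyldiphenylsilyl ether, so only the side-chain carbinol should be freed, with its C–O bond and S configuration untouched.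

**Step 13**
Reactants: 19 the side-chain alcohol; 20 3-methylbut-2-enoic acid
Product: 21 (1S)-1-[(2R,3R)-2-[3-(tert-butyldiphenylsilyloxy)prop-1-en-2-yl]-3-(3-methylbutanoyloxy)-2,3-dihydro-1-benzofuran-5-yl]ethyl 3-methylbut-2-enoate
Conditions: DCC, DMAP (20 mol%), CH2Cl2, 0 °C to rt
Reagents that add atoms: 20 3-methylbut-2-enoic acid, CC(C)=CC(=O)O
Why: Steglich esterification acylates the carbinol at oxygen with retention and avoids the acid chloride and amine conditions under which this acyl group deconjugates through a vinylketene.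

**Step 14**
Reactants: 21 the diester with primary silyl ether
Product: 22 (1S)-1-[(2R,3R)-2-(3-hydroxyprop-1-en-2-yl)-3-(3-methylbutanoyloxy)-2,3-dihydro-1-benzofuran-5-yl]ethyl 3-methylbut-2-enoate
Conditions: Bu4NF, AcOH (1:1), THF, 0 °C to rt
Reagents that add atoms: none
Why: Fluoride cleavage of the primary silyl ether, buffered with acetic acid, should free the allylic alcohol without acyl migration from C3 or loss of either ester.

**Step 15**
Reactants: 22 the allylic alcohol
Product: 23 (1S)-1-[(2R,3R)-3-(3-methylbutanoyloxy)-2-(3-oxoprop-1-en-2-yl)-2,3-dihydro-1-benzofuran-5-yl]ethyl 3-methylbut-2-enoate (target)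
Conditions: TEMPO (10 mol%), PhI(OAc)2, CH2Cl2, rt
Reagents that add atoms: none
Why: Oxoammonium oxidation (TEMPO with PhI(OAc)2) takes a primary allylic alcohol to the enal without over-oxidation and without base, so elimination of the C3 ester through the now acidic C2–H should not be triggered.

**Compound list**
1 | 5-bromo-1-benzofuran-3(2H)-one | O=C1COc2ccc(Br)cc21 | starting material
2 | (3R)-5-bromo-2,3-dihydro-1-benzofuran-3-ol | O[C@H]1COc2ccc(Br)cc21 | intermediate
3 | tributyl(1-ethoxyethenyl)stannane | C=C(OCC)[Sn](CCCC)(CCCC)CCCC | starting material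
4 | (3R)-5-(1-ethoxyethenyl)-2,3-dihydro-1-benzofuran-3-ol | O[C@H]1COc2ccc(C(=C)OCC)cc21 | intermediate (not isolated)
5 | 1-[(3R)-3-hydroxy-2,3-dihydro-1-benzofuran-5-yl]ethan-1-one | O[C@H]1COc2ccc(C(C)=O)cc21 | intermediate
6 | (diethoxyphosphoryl)acetic acid | CCOP(=O)(CC(=O)O)OCC | starting material
7 | (3R)-5-acetyl-2,3-dihydro-1-benzofuran-3-yl (diethoxyphosphoryl)acetate | CCOP(=O)(CC(=O)O[C@H]1COc2ccc(C(C)=O)cc21)OCC | intermediate
8 | (3R)-5-[(1S)-1-hydroxyethyl]-2,3-dihydro-1-benzofuran-3-yl (diethoxyphosphoryl)acetate | CCOP(=O)(CC(=O)O[C@H]1COc2ccc([C@H](C)O)cc21)OCC | intermediate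
9 | (3R)-5-[(1S)-1-(triethylsilyloxy)ethyl]-2,3-dihydro-1-benzofuran-3-yl (diethoxyphosphoryl)acetate | CCOP(=O)(CC(=O)O[C@H]1COc2ccc([C@H](C)O[Si](CC)(CC)CC)cc21)OCC | intermediate
10 | (3R)-5-[(1S)-1-(triethylsilyloxy)ethyl]-2,3-dihydro-1-benzofuran-3-yl diazo(diethoxyphosphoryl)acetate | CCOP(=O)(C(=[N+]=[N-])C(=O)O[C@H]1COc2ccc([C@H](C)O[Si](CC)(CC)CC)cc21)OCC | intermediate
11 | diethyl [(3R,3aS,8bR)-2-oxo-7-[(1S)-1-(triethylsilyloxy)ethyl]-2,3,3a,8b-tetrahydrofuro[3,2-b][1]benzofuran-3-yl]phosphonate | O=C1O[C@@H]2c3cc([C@H](C)O[Si](CC)(CC)CC)ccc3O[C@@H]2[C@H]1P(=O)(OCC)OCC | intermediate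
12 | formaldehyde | C=O | starting material
13 | (3aR,8bR)-3-methylidene-7-[(1S)-1-(triethylsilyloxy)ethyl]-3a,8b-dihydrofuro[3,2-b][1]benzofuran-2(3H)-one | O=C1O[C@@H]2c3cc([C@H](C)O[Si](CC)(CC)CC)ccc3O[C@@H]2C1=C | intermediate
14 | (3aR,8bR)-3-methylidene-7-[(1S)-1-(triethylsilyloxy)ethyl]-2,3,3a,8b-tetrahydrofuro[3,2-b][1]benzofuran-2-ol (lactol, present as its aluminium alkoxide, anomeric centre undefined) | OC1O[C@@H]2c3cc([C@H](C)O[Si](CC)(CC)CC)ccc3O[C@@H]2C1=C | intermediate (not isolated)
15 | (2R,3R)-2-(3-hydroxyprop-1-en-2-yl)-5-[(1S)-1-(triethylsilyloxy)ethyl]-2,3-dihydro-1-benzofuran-3-ol | C=C(CO)[C@H]1Oc2ccc([C@H](C)O[Si](CC)(CC)CC)cc2[C@H]1O | intermediate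
16 | (2R,3R)-2-[3-(tert-butyldiphenylsilyloxy)prop-1-en-2-yl]-5-[(1S)-1-(triethylsilyloxy)ethyl]-2,3-dihydro-1-benzofuran-3-ol | C=C(CO[Si](c3ccccc3)(c3ccccc3)C(C)(C)C)[C@H]1Oc2ccc([C@H](C)O[Si](CC)(CC)CC)cc2[C@H]1O | intermediate
17 | 3-methylbutanoyl chloride | CC(C)CC(=O)Cl | starting material
18 | (2R,3R)-2-[3-(tert-butyldiphenylsilyloxy)prop-1-en-2-yl]-5-[(1S)-1-(triethylsilyloxy)ethyl]-2,3-dihydro-1-benzofuran-3-yl 3-methylbutanoate | C=C(CO[Si](c3ccccc3)(c3ccccc3)C(C)(C)C)[C@H]1Oc2ccc([C@H](C)O[Si](CC)(CC)CC)cc2[C@H]1OC(=O)CC(C)C | intermediate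
19 | (2R,3R)-2-[3-(tert-butyldiphenylsilyloxy)prop-1-en-2-yl]-5-[(1S)-1-hydroxyethyl]-2,3-dihydro-1-benzofuran-3-yl 3-methylbutanoate | C=C(CO[Si](c3ccccc3)(c3ccccc3)C(C)(C)C)[C@H]1Oc2ccc([C@H](C)O)cc2[C@H]1OC(=O)CC(C)C | intermediate
20 | 3-methylbut-2-enoic acid | CC(C)=CC(=O)O | starting material
21 | (1S)-1-[(2R,3R)-2-[3-(tert-butyldiphenylsilyloxy)prop-1-en-2-yl]-3-(3-methylbutanoyloxy)-2,3-dihydro-1-benzofuran-5-yl]ethyl 3-methylbut-2-enoate | C=C(CO[Si](c3ccccc3)(c3ccccc3)C(C)(C)C)[C@H]1Oc2ccc([C@H](C)OC(=O)C=C(C)C)cc2[C@H]1OC(=O)CC(C)C | intermediate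
22 | (1S)-1-[(2R,3R)-2-(3-hydroxyprop-1-en-2-yl)-3-(3-methylbutanoyloxy)-2,3-dihydro-1-benzofuran-5-yl]ethyl 3-methylbut-2-enoate | C=C(CO)[C@H]1Oc2ccc([C@H](C)OC(=O)C=C(C)C)cc2[C@H]1OC(=O)CC(C)C | intermediate
23 | (1S)-1-[(2R,3R)-3-(3-methylbutanoyloxy)-2-(3-oxoprop-1-en-2-yl)-2,3-dihydro-1-benzofuran-5-yl]ethyl 3-methylbut-2-enoate | C=C(C=O)[C@H]1Oc2ccc([C@H](C)OC(=O)C=C(C)C)cc2[C@H]1OC(=O)CC(C)C | target

**Step count**
Total steps: 15. Longest linear sequence: 15 steps (1 to 23).

**Steps most likely to fail**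

Step 7. The carbenoid may be diverted before it reaches C2–H: by electrophilic attack on the arene at C4, by insertion into the benzylic C3–H bond to a β-lactone, or by thermal ionisation of the benzylic ester with aromatisation to a benzofuran. The fallback sets out from 9 and comes back at 13. It replaces the doubly stabilised carbenoid by an acceptor-only one under a chiral dirhodium carboxamidate, a catalyst class known to favour γ-lactones by insertion next to ether oxygen at lower temperature, and it brings the methylene in afterwards without a phosphonate. K2CO3 in methanol at 0 °C should remove the phosphonoacetyl group from 9 to give (3R)-5-[(1S)-1-(triethylsilyloxy)ethyl]-2,3-dihydro-1-benzofuran-3-ol F1. Bromoacetyl bromide and pyridine should then give the bromoacetate (3R)-5-[(1S)-1-(triethylsilyloxy)ethyl]-2,3-dihydro-1-benzofuran-3-yl bromoacetate F2, and N,N'-ditosylhydrazine with DBU in THF should convert it into (3R)-5-[(1S)-1-(triethylsilyloxy)ethyl]-2,3-dihydro-1-benzofuran-3-yl diazoacetate F3. With Rh2(MEPY)4 (dirhodium tetrakis[methyl 2-oxopyrrolidine-5-carboxylate], divalent rhodium; whichever enantiomer matches C3) in CH2Cl2 at 40 °C, F3 should close to the phosphonate-free cis-fused lactone (3aR,8bR)-7-[(1S)-1-(triethylsilyloxy)ethyl]-3a,8b-dihydrofuro[3,2-b][1]benzofuran-2(3H)-one F4. Heating with tert-butoxybis(dimethylamino)methane in toluene at 80 °C should give the aminomethylene lactone (3E,3aR,8bR)-3-[(dimethylamino)methylidene]-7-[(1S)-1-(triethylsilyloxy)ethyl]-3a,8b-dihydrofuro[3,2-b][1]benzofuran-2(3H)-one F5. Conjugate reduction with i-Bu2AlH at −78 °C and loss of dimethylamine on work-up should then deliver 13, so this detour also stands in for step 8.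

Step 2. The ring carbinol may dehydrate to the aromatic benzofuran, or lose configuration by ionisation, under the tin halide at 100 °C or during the acidic hydrolysis of the enol ether. The fallback sets out from 2 and comes back at 5, and it replaces the palladium coupling by an organolithium acylation that needs neither heat nor acid. t-BuMe2SiCl and imidazole should give tert-butyl{[(3R)-5-bromo-2,3-dihydro-1-benzofuran-3-yl]oxy}dimethylsilane F6. Bromine–lithium exchange with n-BuLi in THF at −78 °C and addition of N-methoxy-N-methylacetamide should give 1-[(3R)-3-(tert-butyldimethylsilyloxy)-2,3-dihydro-1-benzofuran-5-yl]ethan-1-one F7, and Bu4NF buffered with AcOH should return 5.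

Step 12. The two silyl ethers may not be told apart cleanly, or the electron-rich benzylic C–O bonds may ionise in the HF medium, with loss of the side-chain configuration. The fallback sets out from 18 and comes back at 23, and it gives up protecting-group discrimination in favour of a chemoselective oxidation. Excess Bu4NF with AcOH in THF should remove both silyl groups to give (2R,3R)-5-[(1S)-1-hydroxyethyl]-2-(3-hydroxyprop-1-en-2-yl)-2,3-dihydro-1-benzofuran-3-yl 3-methylbutanoate F8. TEMPO with PhI(OAc)2 should oxidise only the primary allylic alcohol, the secondary benzylic one reacting far more slowly, to give (2R,3R)-5-[(1S)-1-hydroxyethyl]-2-(3-oxoprop-1-en-2-yl)-2,3-dihydro-1-benzofuran-3-yl 3-methylbutanoate F9. Steglich esterification of F9 with 20 (DCC, catalytic DMAP, 0 °C) should then give 23 directly.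

**Further compounds**
F1 | step 7 | (3R)-5-[(1S)-1-(triethylsilyloxy)ethyl]-2,3-dihydro-1-benzofuran-3-ol | O[C@H]1COc2ccc([C@H](C)O[Si](CC)(CC)CC)cc21
F2 | step 7 | (3R)-5-[(1S)-1-(triethylsilyloxy)ethyl]-2,3-dihydro-1-benzofuran-3-yl bromoacetate | BrCC(=O)O[C@H]1COc2ccc([C@H](C)O[Si](CC)(CC)CC)cc21
F3 | step 7 | (3R)-5-[(1S)-1-(triethylsilyloxy)ethyl]-2,3-dihydro-1-benzofuran-3-yl diazoacetate | [N-]=[N+]=CC(=O)O[C@H]1COc2ccc([C@H](C)O[Si](CC)(CC)CC)cc21
F4 | step 7 | (3aR,8bR)-7-[(1S)-1-(triethylsilyloxy)ethyl]-3a,8b-dihydrofuro[3,2-b][1]benzofuran-2(3H)-one | O=C1O[C@@H]2c3cc([C@H](C)O[Si](CC)(CC)CC)ccc3O[C@@H]2C1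
F5 | step 7 | (3E,3aR,8bR)-3-[(dimethylamino)methylidene]-7-[(1S)-1-(triethylsilyloxy)ethyl]-3a,8b-dihydrofuro[3,2-b][1]benzofuran-2(3H)-one | O=C1O[C@@H]2c3cc([C@H](C)O[Si](CC)(CC)CC)ccc3O[C@@H]2/C1=C\N(C)C
F6 | step 2 | tert-butyl{[(3R)-5-bromo-2,3-dihydro-1-benzofuran-3-yl]oxy}dimethylsilane | CC(C)(C)[Si](C)(C)O[C@H]1COc2ccc(Br)cc21
F7 | step 2 | 1-[(3R)-3-(tert-butyldimethylsilyloxy)-2,3-dihydro-1-benzofuran-5-yl]ethan-1-one | CC(C)(C)[Si](C)(C)O[C@H]1COc2ccc(C(C)=O)cc21
F8 | step 12 | (2R,3R)-5-[(1S)-1-hydroxyethyl]-2-(3-hydroxyprop-1-en-2-yl)-2,3-dihydro-1-benzofuran-3-yl 3-methylbutanoate | C=C(CO)[C@H]1Oc2ccc([C@H](C)O)cc2[C@H]1OC(=O)CC(C)C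
F9 | step 12 | (2R,3R)-5-[(1S)-1-hydroxyethyl]-2-(3-oxoprop-1-en-2-yl)-2,3-dihydro-1-benzofuran-3-yl 3-methylbutanoate | C=C(C=O)[C@H]1Oc2ccc([C@H](C)O)cc2[C@H]1OC(=O)CC(C)C
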